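If each flask took its character from the temperature at which its substrate was used up, the two earlier runs would give us the two ends between which to place today's pair.

| flask | substrate | partner | temperature | remark | time |
|---|---|---|---|---|---|
| north-east | 6 mM | 24 mM (fed, over 25 min) | −35 °C | run made earlier |  |
| east | 9 mM | 24 mM (fed, over 25 min) | −24 °C | run made earlier |  |
| Friday's | 12 mM | 24.0 mM (fed, over 25 min) |  | at −40 °C throughout | 150 min |
| Wednesday's | 12 mM | 24.0 mM (fed, over 25 min) |  | at −40 °C until 25 min, from then on at −20 °C | 50 min |

| run | time / min | target / % | homo product / % |
|---|---|---|---|
| north-east | 6.00 | 7 | 30 |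
| north-east | 12.0 | 26 | 40 |
| north-east | 20.0 | 46 | 44 |
| north-east | 25.0 | 48 | 43 |
| north-east | 30.0 | 52 | 43 |
| north-east | 40.0 | 52 | 46 |
| east | 1.00 | 0 | 21 |
| east | 4.00 | 7 | 58 |
| east | 6.00 | 14 | 66 |
| east | 10.0 | 15 | 72 |
| east | 15.0 | 21 | 70 |
| east | 20.0 | 20 | 73 |

(readings scatter by 1.5 percentage points)

- in percentages every species weighs as the substrate in it: one homo product counts as two
- the numbers in the tables scatter with a standard deviation of 1.5 percentage points
- a reading or a percentage of target counts all its forms, free or not

- which of the two ends with the higher share of target in all that became target or homo product ("neither" if they lie within 2 percentage points) (Friday's / Wednesday's / neither)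
- share of target in all that became target or homo product, Friday's
- share of target in all that became target or homo product, Wednesday's

We take the share of target among the two products (the selectivity) from the last reading of each earlier run.

cold end, north-east run: 52 % / (52 % + 46 %) = 53.1 %

warm end, east run: 20 % / (20 % + 73 %) = 21.5 %

Friday's flask is colder than the north-east run, but it gets 2.00 of partner per substrate against 4.00 there, so we place it below the cold end, by an amount these two runs cannot tell us.

Wednesday's flask is the same as Friday's until 25 min, so any parting comes later. We reckon one way of parting, through what is still unfinished then, and read that from the north-east run at the end of its feed: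

1 − 48 % − 43 % = 9.00 %

This unfinished share is the fraction of the charge not yet in target or homo product. It is a reading, with its scatter. Suppose that part of Wednesday's flask goes on at the warm end while the finished target stays put. Then Wednesday's falls behind Friday's by

9.00 % × (53.1 % − 21.5 %) = 2.8 percentage points

That is just over the margin of 2 points, so we would say Friday's, narrowly.

The forecast says neither, with 45 % for Friday's and 45 % for Wednesday's, on the ground that after the feed “the remainder goes mostly to target at either temperature”. Our reckoning differs from it on the winner.

The flasks give Friday's: 42.6 % for Friday's and 26.2 % for Wednesday's.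

    substrate → open intermediate (k = 0.00567 s⁻¹, Ea = 63.0 kJ mol⁻¹)
    partner → second intermediate (k = 0.00153 s⁻¹, Ea = 74.0 kJ mol⁻¹)
    open intermediate + second intermediate ⇌ target (K = 820 L mol⁻¹, k = 0.238 L mol⁻¹ s⁻¹, Ea = 51.0 kJ mol⁻¹, ΔH = −37.0 kJ mol⁻¹)
    2 open intermediate → homo product (k = 0.0824 L mol⁻¹ s⁻¹, Ea = 51.0 kJ mol⁻¹)
    partner + target ⇌ idle adduct, settled at all times (K = 20.0 L mol⁻¹, ΔH = −39.0 kJ mol⁻¹)
    (constants at −40 °C)

Between the change at 25 min and 50.0 min, Wednesday's homo product gained 15 points, more than the unfinished share of 9.00 %, while its target lost 9.2 points. Friday's flask, kept cold, gained 1.7 points of homo product by 150 min, less than that share, and its target rose by 7.7 points. The temperature programme is the main reason: Friday's flask given Wednesday's programme ends at 11.9 % in place of 42.6 %. Part of Wednesday's loss is the falling back of target to open intermediate and second intermediate: the same Wednesday's run with that step taken away ends at 46.4 %.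

The earlier runs and the new flask were computed for substances that don't exist; scatter was added.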